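**Retrosynthetic overview** (chain numbered C1 lactone carbonyl to C12 methyl)

1. Target 19 ⇒ C8=C9 by cross-metathesis of lactone alcohol 11 (C1–C8) with diacetate 18 (C9–C12).
2. 11 ⇒ C6–C7 bond by cathode-driven, chromium-catalysed anti-methoxyallylation of lactone aldehyde 6 with acrolein dimethyl acetal 7; C5 controls C6 and C7.
3. 6 ⇒ 2-deoxy-D-ribose 1: Wittig, photochemical E→Z isomerisation/lactonisation, glycol cleavage. The dihydropyranone (ring A) is the only ring and is closed first, in step 2.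
4. 18 ⇒ L-threonine 12, which supplies C9–C12 and both acetoxy stereocentres.

Assumption: one step is one numbered operation ending in an isolated product; compounds marked "(not isolated)" are carried on in the same flask or as crude solutions.

**Step 1**
Reactants: 1 2-deoxy-D-ribose; 2 methyl (triphenylphosphoranylidene)acetate
Product: 3 methyl (2E,5S,6R)-5,6,7-trihydroxyhept-2-enoate
Conditions: 2 (1.2 equiv), THF, reflux, 6 h
Reagents that add atoms: none
Why: Wittig olefination of the open-chain aldehyde form of the lactol with a stabilised, non-basic ylide gives the E-enoate without oxa-Michael cyclisation; C5 and C6 come unchanged from the sugar, and any Z isomer converges in step 2.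

**Step 2**
Reactants: 3 methyl (2E,5S,6R)-5,6,7-trihydroxyhept-2-enoate
Product: 5 (6S)-6-[(1R)-1,2-dihydroxyethyl]-5,6-dihydro-2H-pyran-2-one, via Z-enoate triol 4 (not isolated)
Conditions: hν (254 nm, quartz), MeSO3H (5 mol%), MeCN (0.02 M), rt
Reagents that add atoms: none
Why: Photoisomerisation–lactonisation: direct excitation equilibrates E and Z enoates, and only the Z isomer can close the six-membered lactone through the C5 hydroxyl, which drains the photostationary mixture; no stereocentre is touched.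

**Step 3**
Reactants: 5 (6S)-6-[(1R)-1,2-dihydroxyethyl]-5,6-dihydro-2H-pyran-2-one
Product: 6 (2S)-6-oxo-3,6-dihydro-2H-pyran-2-carbaldehyde
Conditions: NaIO4 on wet SiO2, CH2Cl2, rt; filter, concentrate, use at once
Reagents that add atoms: none
Why: Malaprade glycol cleavage; with the C5 oxygen tied up in the lactone only the terminal 1,2-diol is cleaved, and the neutral, anhydrous work-up preserves the epimerisable α-acyloxy aldehyde.

**Step 4**
Reactants: 6 (2S)-6-oxo-3,6-dihydro-2H-pyran-2-carbaldehyde; 7 acrolein dimethyl acetal (3,3-dimethoxyprop-1-ene)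
Product: 11 (6S)-6-[(1S,2R)-1-hydroxy-2-methoxybut-3-en-1-yl]-5,6-dihydro-2H-pyran-2-one, via 3-chloro-3-methoxyprop-1-ene 8 (not isolated), via (E)-3-methoxyallylchromium dichloride 9 (not isolated), via O-trimethylsilyl ether of the adduct 10 (not isolated)
Conditions: CrCl2 (15 mol%), Me3SiCl (2.5 equiv), NaI (20 mol%), n-Bu4NBF4 (0.1 M), THF/DMF 4:1, undivided cell, Al anode, Ni-foam cathode, 5 mA, 2.2 F/mol, −10 °C; then aq. citric acid, MeOH, 0 °C
Reagents that add atoms: none
Why: Proposed new method: a cathode-driven, chromium-catalytic γ-methoxyallylation in which Me3SiCl/iodide ionises acetal 7 to α-chloro ether 8, two equivalents of divalent chromium (regenerated from trivalent chromium at the cathode while the Al anode is consumed) reduce 8 to the (E)-γ-methoxyallyl chromium species 9, and 9 adds to aldehyde 6 through a chair Zimmerman–Traxler transition state (C6–OH/C7–OMe anti) on the Felkin–Anh/Cornforth face opposite the poorly chelating ring C5–O bond (C5–O/C6–OH anti), after which Me3SiCl silylates the chromium alkoxide to 10 and frees the metal; the closest known reactions are the stoichiometric CrCl2/Me3SiI Takai–Utimoto alkoxyallylation of aldehydes with acrolein acetals and the electrochemical chromium-catalysed Nozaki–Hiyama–Kishi coupling of alkenyl and allyl halides.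

**Step 5**
Reactants: 12 L-threonine
Product: 13 (2S,3R)-2,3-dihydroxybutanoic acid
Conditions: NaNO2, 1 M H2SO4, H2O, 0 °C → rt
Reagents that add atoms: water, O
Why: Diazotisation of the α-amino acid with net retention at C2 (double inversion through the α-lactone formed by carboxylate participation); C3 is untouched.

**Step 6**
Reactants: 13 (2S,3R)-2,3-dihydroxybutanoic acid
Product: 14 methyl (4S,5R)-2,2,5-trimethyl-1,3-dioxolane-4-carboxylate
Conditions: Me2C(OMe)2, MeOH, TsOH·H2O (cat.), 50 °C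
Reagents that add atoms: 2,2-dimethoxypropane, COC(C)(C)OC; methanol, CO
Why: One-pot Fischer esterification and acetonide formation; the threo diol gives the strain-free trans-dioxolane and no stereocentre is involved.

**Step 7**
Reactants: 14 methyl (4S,5R)-2,2,5-trimethyl-1,3-dioxolane-4-carboxylate
Product: 16 (4R,5R)-4-ethenyl-2,2,5-trimethyl-1,3-dioxolane, via dioxolane aldehyde 15 (not isolated)
Conditions: i-Bu2AlH (1.05 equiv), CH2Cl2, −78 °C; then Ph3P=CH2 (from Ph3PCH3Br, KOtBu, THF), −78 °C → rt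
Reagents that add atoms: methylenetriphenylphosphorane (from methyltriphenylphosphonium bromide), C=P(c1ccccc1)(c1ccccc1)c1ccccc1
Why: Half-reduction of the ester stops at the aluminium hemiacetal at −78 °C, and the labile aldehyde is trapped in the same flask by Wittig methylenation; the trans-dioxolane is the stable epimer, so C10 is not eroded.

**Step 8**
Reactants: 16 (4R,5R)-4-ethenyl-2,2,5-trimethyl-1,3-dioxolane
Product: 18 (3R,4R)-pent-1-ene-3,4-diyl diacetate, via pentenediol 17 (not isolated)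
Conditions: Amberlyst-15 (H+ form), MeOH, 40 °C; filter, concentrate; Ac2O, pyridine, DMAP (cat.), CH2Cl2, 0 °C → rt
Reagents that add atoms: acetic anhydride, CC(=O)OC(C)=O
Why: Acid-catalysed transacetalisation frees the diol, and nucleophilic-catalysed acylation caps both hydroxyls with no C–O bond to a stereocentre broken.

**Step 9**
Reactants: 11 (6S)-6-[(1S,2R)-1-hydroxy-2-methoxybut-3-en-1-yl]-5,6-dihydro-2H-pyran-2-one; 18 (3R,4R)-pent-1-ene-3,4-diyl diacetate
Product: 19 (6S)-6-[(1S,2R,3E,5R,6R)-5,6-diacetoxy-1-hydroxy-2-methoxyhept-3-en-1-yl]-5,6-dihydro-2H-pyran-2-one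
Conditions: second-generation Hoveyda–Grubbs catalyst RuCl2(H2IMes)(=CH-C6H4-2-O-i-Pr) (5–8 mol%), 18 (3 equiv), 1,4-benzoquinone (10 mol%), CH2Cl2, 40 °C
Reagents that add atoms: none
Why: Olefin cross-metathesis of two terminal alkenes with loss of ethene gives the thermodynamically favoured E-alkene; the electron-poor ring alkene is inert, the excess of 18 suppresses homodimer of 11, and no stereocentre is touched.

**Compound list**

1 | 2-deoxy-D-ribose (pyranose form, anomer mixture) | OC1C[C@H](O)[C@H](O)CO1 | starting material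
2 | methyl (triphenylphosphoranylidene)acetate | COC(=O)C=P(c1ccccc1)(c1ccccc1)c1ccccc1 | starting material
3 | methyl (2E,5S,6R)-5,6,7-trihydroxyhept-2-enoate | COC(=O)/C=C/C[C@H](O)[C@H](O)CO | intermediate
4 | methyl (2Z,5S,6R)-5,6,7-trihydroxyhept-2-enoate (not isolated) | COC(=O)/C=C\C[C@H](O)[C@H](O)CO | intermediate
5 | (6S)-6-[(1R)-1,2-dihydroxyethyl]-5,6-dihydro-2H-pyran-2-one | OC[C@@H](O)[C@@H]1CC=CC(=O)O1 | intermediate
6 | (2S)-6-oxo-3,6-dihydro-2H-pyran-2-carbaldehyde | O=C[C@@H]1CC=CC(=O)O1 | intermediate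
7 | acrolein dimethyl acetal (3,3-dimethoxyprop-1-ene) | COC(OC)C=C | starting material
8 | 3-chloro-3-methoxyprop-1-ene (not isolated) | COC(Cl)C=C | intermediate
9 | (E)-3-methoxyallylchromium dichloride, trivalent chromium (not isolated) | CO/C=C/C[Cr](Cl)Cl | intermediate
10 | (6S)-6-[(1S,2R)-2-methoxy-1-(trimethylsilyloxy)but-3-en-1-yl]-5,6-dihydro-2H-pyran-2-one (not isolated) | CO[C@H](C=C)[C@@H](O[Si](C)(C)C)[C@@H]1CC=CC(=O)O1 | intermediate
11 | (6S)-6-[(1S,2R)-1-hydroxy-2-methoxybut-3-en-1-yl]-5,6-dihydro-2H-pyran-2-one | CO[C@H](C=C)[C@@H](O)[C@@H]1CC=CC(=O)O1 | intermediate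
12 | L-threonine, (2S,3R)-2-amino-3-hydroxybutanoic acid | C[C@@H](O)[C@H](N)C(=O)O | starting material
13 | (2S,3R)-2,3-dihydroxybutanoic acid | C[C@@H](O)[C@H](O)C(=O)O | intermediate
14 | methyl (4S,5R)-2,2,5-trimethyl-1,3-dioxolane-4-carboxylate | C[C@H]1OC(C)(C)O[C@@H]1C(=O)OC | intermediate
15 | (4S,5R)-2,2,5-trimethyl-1,3-dioxolane-4-carbaldehyde (not isolated) | C[C@H]1OC(C)(C)O[C@@H]1C=O | intermediate
16 | (4R,5R)-4-ethenyl-2,2,5-trimethyl-1,3-dioxolane | C[C@H]1OC(C)(C)O[C@@H]1C=C | intermediate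
17 | (3R,4R)-pent-1-ene-3,4-diol (not isolated) | C=C[C@@H](O)[C@@H](C)O | intermediate
18 | (3R,4R)-pent-1-ene-3,4-diyl diacetate | C=C[C@@H](OC(C)=O)[C@@H](C)OC(C)=O | intermediate
19 | (6S)-6-[(1S,2R,3E,5R,6R)-5,6-diacetoxy-1-hydroxy-2-methoxyhept-3-en-1-yl]-5,6-dihydro-2H-pyran-2-one | CO[C@H](/C=C/[C@@H](OC(C)=O)[C@@H](C)OC(C)=O)[C@@H](O)[C@@H]1CC=CC(=O)O1 | target

**Step count and risk**

Total steps: 9 (steps 1–4 for fragment A, steps 5–8 for fragment B, step 9 for the union). Longest linear sequence: 5 (steps 1–4 then 9, or steps 5–8 then 9).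

The three steps most likely to fail:

**Step 4 (the proposed new method).** Risks are poor chromium turnover at the cathode, direct reduction of 6 or 8, and modest facial selectivity. The fallback sets out from 6 and comes back at 11, using known uncatalysed allylboration in place of the chromium cycle. Methyl propargyl ether is hydroborated with pinacolborane (Cp2Zr(H)Cl cat.) to 2-[(1E)-3-methoxyprop-1-en-1-yl]-4,4,5,5-tetramethyl-1,3,2-dioxaborolane F1. A cationic iridium catalyst ([Ir(cod)(PPh2Me)2]PF6, activated with H2) moves the double bond to give the (E)-γ-methoxyallylboronate 2-[(2E)-3-methoxyprop-2-en-1-yl]-4,4,5,5-tetramethyl-1,3,2-dioxaborolane F2. F2 adds to 6 in toluene at rt through the same closed chair and the same Cornforth face (anti,anti) to give the pinacol borate of the adduct F3, which aqueous work-up hydrolyses to 11.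

**Step 2.** Risks are a slow or incomplete photostationary drain, or photodimerisation of the product lactone. The fallback sets out from 3 and comes back at 5 by ground-state chemistry. PhSH with catalytic Et3N adds to the enoate to give methyl (5S,6R)-5,6,7-trihydroxy-3-(phenylsulfanyl)heptanoate F4 (C3 epimers are irrelevant). Catalytic TsOH in toluene at 60 °C closes the δ-lactone to (6S)-6-[(1R)-1,2-dihydroxyethyl]-4-(phenylsulfanyl)oxan-2-one F5. mCPBA (1 equiv, −78 °C) gives (6S)-6-[(1R)-1,2-dihydroxyethyl]-4-(phenylsulfinyl)oxan-2-one F6, and warming in toluene (80 °C, CaCO3) brings about syn-elimination toward the acidic C3 hydrogens to give 5.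

**Step 9.** Risks are that two secondary allylic, oxygenated alkenes couple slowly, and that 11 dimerises or its allylic ether isomerises. The fallback sets out from 14 and 11 and comes back at 19, replacing metathesis by a Julia–Kocienski olefination.

- Sulfone partner: LiAlH4 reduces 14 to [(4R,5R)-2,2,5-trimethyl-1,3-dioxolan-4-yl]methanol F7. Mitsunobu reaction with 1-phenyl-1H-tetrazole-5-thiol (PPh3, DIAD) gives 1-phenyl-5-({[(4S,5R)-2,2,5-trimethyl-1,3-dioxolan-4-yl]methyl}sulfanyl)-1H-tetrazole F8. (NH4)6Mo7O24/H2O2 oxidises it to 1-phenyl-5-({[(4S,5R)-2,2,5-trimethyl-1,3-dioxolan-4-yl]methyl}sulfonyl)-1H-tetrazole F9.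
- Aldehyde partner: 11 is silylated (TBSOTf, 2,6-lutidine) to (6S)-6-[(1S,2R)-1-(tert-butyldimethylsilyloxy)-2-methoxybut-3-en-1-yl]-5,6-dihydro-2H-pyran-2-one F10. Selective ozonolysis of the terminal alkene (O3, CH2Cl2, −78 °C; PPh3) gives (2S,3S)-3-(tert-butyldimethylsilyloxy)-2-methoxy-3-[(2S)-6-oxo-3,6-dihydro-2H-pyran-2-yl]propanal F11.
- Union and endgame: KN(SiMe3)2 added to F9 and F11 in DME at −60 °C (Barbier mode) gives the E-alkene (6S)-6-{(1S,2R,3E)-1-(tert-butyldimethylsilyloxy)-2-methoxy-4-[(4R,5R)-2,2,5-trimethyl-1,3-dioxolan-4-yl]but-3-en-1-yl}-5,6-dihydro-2H-pyran-2-one F12. Aqueous 80% AcOH at 40 °C removes only the acetonide to give (6S)-6-[(1S,2R,3E,5R,6R)-1-(tert-butyldimethylsilyloxy)-5,6-dihydroxy-2-methoxyhept-3-en-1-yl]-5,6-dihydro-2H-pyran-2-one F13. Ac2O/pyridine/DMAP gives (6S)-6-[(1S,2R,3E,5R,6R)-5,6-diacetoxy-1-(tert-butyldimethylsilyloxy)-2-methoxyhept-3-en-1-yl]-5,6-dihydro-2H-pyran-2-one F14, and HF·pyridine in THF removes the silyl group to give 19.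

**Further compounds**

F1 | step 4 | 2-[(1E)-3-methoxyprop-1-en-1-yl]-4,4,5,5-tetramethyl-1,3,2-dioxaborolane | COC/C=C/B1OC(C)(C)C(C)(C)O1
F2 | step 4 | 2-[(2E)-3-methoxyprop-2-en-1-yl]-4,4,5,5-tetramethyl-1,3,2-dioxaborolane | CO/C=C/CB1OC(C)(C)C(C)(C)O1
F3 | step 4 | (6S)-6-{(1S,2R)-2-methoxy-1-[(4,4,5,5-tetramethyl-1,3,2-dioxaborolan-2-yl)oxy]but-3-en-1-yl}-5,6-dihydro-2H-pyran-2-one | CO[C@H](C=C)[C@@H](OB1OC(C)(C)C(C)(C)O1)[C@@H]1CC=CC(=O)O1
F4 | step 2 | methyl (5S,6R)-5,6,7-trihydroxy-3-(phenylsulfanyl)heptanoate | COC(=O)CC(Sc1ccccc1)C[C@H](O)[C@H](O)CO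
F5 | step 2 | (6S)-6-[(1R)-1,2-dihydroxyethyl]-4-(phenylsulfanyl)oxan-2-one | OC[C@@H](O)[C@@H]1CC(Sc2ccccc2)CC(=O)O1
F6 | step 2 | (6S)-6-[(1R)-1,2-dihydroxyethyl]-4-(phenylsulfinyl)oxan-2-one | OC[C@@H](O)[C@@H]1CC(S(=O)c2ccccc2)CC(=O)O1
F7 | step 9 | [(4R,5R)-2,2,5-trimethyl-1,3-dioxolan-4-yl]methanol | C[C@H]1OC(C)(C)O[C@@H]1CO
F8 | step 9 | 1-phenyl-5-({[(4S,5R)-2,2,5-trimethyl-1,3-dioxolan-4-yl]methyl}sulfanyl)-1H-tetrazole | C[C@H]1OC(C)(C)O[C@@H]1CSc1nnnn1-c1ccccc1
F9 | step 9 | 1-phenyl-5-({[(4S,5R)-2,2,5-trimethyl-1,3-dioxolan-4-yl]methyl}sulfonyl)-1H-tetrazole | C[C@H]1OC(C)(C)O[C@@H]1CS(=O)(=O)c1nnnn1-c1ccccc1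
F10 | step 9 | (6S)-6-[(1S,2R)-1-(tert-butyldimethylsilyloxy)-2-methoxybut-3-en-1-yl]-5,6-dihydro-2H-pyran-2-one | CO[C@H](C=C)[C@@H](O[Si](C)(C)C(C)(C)C)[C@@H]1CC=CC(=O)O1
F11 | step 9 | (2S,3S)-3-(tert-butyldimethylsilyloxy)-2-methoxy-3-[(2S)-6-oxo-3,6-dihydro-2H-pyran-2-yl]propanal | CO[C@H](C=O)[C@@H](O[Si](C)(C)C(C)(C)C)[C@@H]1CC=CC(=O)O1
F12 | step 9 | (6S)-6-{(1S,2R,3E)-1-(tert-butyldimethylsilyloxy)-2-methoxy-4-[(4R,5R)-2,2,5-trimethyl-1,3-dioxolan-4-yl]but-3-en-1-yl}-5,6-dihydro-2H-pyran-2-one | CO[C@H](/C=C/[C@H]1OC(C)(C)O[C@@H]1C)[C@@H](O[Si](C)(C)C(C)(C)C)[C@@H]1CC=CC(=O)O1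
F13 | step 9 | (6S)-6-[(1S,2R,3E,5R,6R)-1-(tert-butyldimethylsilyloxy)-5,6-dihydroxy-2-methoxyhept-3-en-1-yl]-5,6-dihydro-2H-pyran-2-one | CO[C@H](/C=C/[C@@H](O)[C@@H](C)O)[C@@H](O[Si](C)(C)C(C)(C)C)[C@@H]1CC=CC(=O)O1
F14 | step 9 | (6S)-6-[(1S,2R,3E,5R,6R)-5,6-diacetoxy-1-(tert-butyldimethylsilyloxy)-2-methoxyhept-3-en-1-yl]-5,6-dihydro-2H-pyran-2-one | CO[C@H](/C=C/[C@@H](OC(C)=O)[C@@H](C)OC(C)=O)[C@@H](O[Si](C)(C)C(C)(C)C)[C@@H]1CC=CC(=O)O1
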